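In a one-step world E goes over into Q and keeps going, so we ask first whether the earlier runs stop.

all flasks: D 1.1 mol%
- amber: E 0.50 mM; run made earlier
- grey: E 2 mM; run made earlier
- flask: E 1.0 mM; time 2.0 min

| run | time / min | Q / % | E / % |
|---|---|---|---|
| amber | 0.333 | 74 | 29 |
| amber | 0.833 | 71 | 26 |
| amber | 1.50 | 72 | 28 |
| amber | 2.50 | 71 | 29 |
| grey | 0.667 | 92 | 8 |
| grey | 1.33 | 89 | 5 |
| grey | 2.00 | 93 | 7 |
| grey | 2.50 | 92 | 6 |

(standard deviation of a reading: 1.5 percentage points)

- the average divides the monomer in chains by the number of chains begun, living and dead together
- the numbers in the tables scatter by 1.5 percentage points (one standard deviation)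
- what may be going on: D + Q -> Z; E + J -> Q + J; D -> L; Q + J -> E + J; E + D -> J + Q
- the earlier runs do not show the number of chains; that part of a forecast is a guess

* average number of monomer units in a chain (chains begun, living or dead) at 2.0 min
* part of the E that has reacted at 2.0 min

They do stop: the amber run shows 29 % of its E at 0.333 min and 29 % at 2.50 min, with no change beyond the scatter of 1.5 percentage points.

Where do they stop? The percentages differ, but the amounts agree within the scatter. The amber readings average 0.140 mM of E, and the grey readings 0.130 mM, from a charge 4.00 times as large. We call the amber figure the floor of E, the amount left beside Q in these runs; the usual term is equilibrium monomer concentration.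

Does our flask reach the floor? Its charge of 1.0 mM lies between those of the two runs, and its 2.0 min is 6.01 times the 0.333 min at which the amber run was already flat, so we expect it there. For the flask we reckon 86.0 % reacted. If each D begins one chain, the 0.0110 mM of D gives 78.2 units per chain, but that count is a guess.

The forecast gives 86 % reacted and a longer chain of 85 units, holding of that length that “the range is skewed high”.

The flask gives 86.0 % reacted and 88.2 units per chain.

    D + Q → Z (k = 61.0 M⁻¹ s⁻¹)
    E + J → Q + J, rate k2*[J]*[E] (k = 1.50 × 10⁵ M⁻¹ s⁻¹)
    D → L (k = 0.0650 s⁻¹)
    Q + J → E + J, rate k4*[J] as long as [Q] is above zero (k = 21.0 s⁻¹)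
    E + D → J + Q (k = 1400 M⁻¹ s⁻¹)

The slowest mode of the flask, as it stands at 2.00 min, has a half-life of 2.21 s, short against the 2.0 min of the run, which is 54.3 such half-lives long. The E left in the flask at that time is 14 %, or 0.140 mM, beside a floor of 0.140 mM. For the neighbour flask charged with 0.25 mM of E, at the same loading, that floor gives 44.0 % reacted, and that flask stands at 44.1 %.

The data were computed with made-up constants; noise was put on by code.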